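**Assumptions**
- (R)-Lavandulol is commercially available as the natural enantiomer. If only the racemate is at hand, lipase transesterification (vinyl acetate) resolves it.
- The benzoyl enol and the 1,3-dione tautomers interconvert, so the enol drawn in the target and the tautomer drawn for 6 and 7 are the same compounds.
- The target is the C7 diastereomer written in the SMILES, and C7 is taken directly from (R)-lavandulol. The diastereomer 9 that forms alongside it is assumed to be separable by HPLC.

**Retrosynthesis**
1. The target is a bicyclo[3.3.1]nonane-2,4,9-trione. Ring B (C1–C5, C9) is the benzoylphloroglucinol ring, and ring A (C1, C5–C8, C9) derives from a lavandulyl chain.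
2. Ring A is formed last. C1–C8 is disconnected as a Markovnikov hydroalkylation of an isopropenyl group by the C1 enol carbon, which creates the gem-dimethyl C8.
3. C5–C6 is disconnected as an alkylative dearomatization of 3,5-diprenyl-2,4,6-trihydroxybenzophenone with (R)-lavandulyl iodide.
4. C7 comes from (R)-lavandulol with no change in geometry. Its CIP label changes from R to S only because the substituent priorities change. C1 is fixed by the bicycle once C5 is set.

**Step 1**
Reactants: 1 (2,4,6-trihydroxybenzophenone) and 2 (prenyl bromide, 2.2 equiv)
Product: 3 (3,5-bis(3-methylbut-2-enyl)-2,4,6-trihydroxybenzophenone)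
Conditions: KOH, MeOH/H2O, 0 °C → rt
Reagents that add atoms: prenyl bromide, CC(C)=CCBr, supplies both prenyl groups.
Why: Double C-alkylation (SN2) of the phenolate occurs at the two ring carbons that are flanked by two phenolic carbons, and the benzoyl-bearing carbon is blocked. The yield is statistical (about 30%), with O-prenyl and triprenyl by-products. No stereocenters are formed.

**Step 2**
Reactants: 4 ((R)-lavandulol)
Product: 5 ((R)-lavandulyl iodide)
Conditions: I2, PPh3, imidazole, CH2Cl2, 0 °C → rt
Reagents that add atoms: iodine, II (the iodine atom ends up in 5).
Why: Appel-type (Garegg–Samuelsson) SN2 at the primary CH2OH is neutral, so the alkenes survive. The stereocenter is β to the reacting carbon and is untouched, so the geometry is retained.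

**Step 3**
Reactants: 3 and 5 (1.5 equiv)
Product: 6 plus 7, a roughly 1:1 mixture of C5 epimers. 6 is the desired epimer and 7 is its C5 epimer.
Conditions: LiHMDS (2.2 equiv), THF, −78 °C; then 5, DMPU, −78 → 25 °C
Reagents that add atoms: (R)-lavandulyl iodide 5, IC[C@@H](C(C)=C)CC=C(C)C, supplies the lavandulyl group.
Why: Alkylative dearomatization. The dianion is C-alkylated at a prenyl-bearing ring carbon between the two enolate carbonyls, which gives a quaternary C5 (prenyl plus lavandulyl CH2) and a non-aromatic trione enol. The remote C7 center only weakly biases the new C5 center, so both epimers form. Both are carried forward because each cyclizes in step 4 to a bicyclic PPAP skeleton.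

**Step 4**
Reactants: 6 and 7 (mixture)
Product: 8 (target) from 6, and 9 (diastereomer of 8) from 7, separated by HPLC
Conditions: Ph3PAuCl (5 mol %), AgOTf (5 mol %), toluene, 50 °C; then HPLC separation
Reagents that add atoms: none (isomerization).
Why: Au(I)-catalysed intramolecular Markovnikov hydroalkylation (6-exo) of the enolized 1,3-dione carbon C1 onto the 1,1-disubstituted isopropenyl group. This forms C1–C8, and the =CH2 terminus becomes CH3. The bridge geometry fixes C1 relative to C5, and C7 keeps its configuration. Epimer 6 gives 8 and epimer 7 gives 9.

**Compound list**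
1 | 2,4,6-trihydroxybenzophenone | O=C(c1ccccc1)c1c(O)cc(O)cc1O | starting material
2 | prenyl bromide | CC(C)=CCBr | starting material
3 | 3,5-bis(3-methylbut-2-enyl)-2,4,6-trihydroxybenzophenone | O=C(c1ccccc1)c1c(O)c(CC=C(C)C)c(O)c(CC=C(C)C)c1O | intermediate
4 | (R)-lavandulol | OC[C@@H](C(C)=C)CC=C(C)C | starting material
5 | (R)-lavandulyl iodide | IC[C@@H](C(C)=C)CC=C(C)C | intermediate
6 | dearomatized trione, desired C5 epimer (one tautomer drawn) | CC(C)=CC[C@H](C(C)=C)C[C@@]1(CC=C(C)C)C(=O)C(C(=O)c2ccccc2)C(O)=C(CC=C(C)C)C1=O | intermediate
7 | C5 epimer of 6 | CC(C)=CC[C@H](C(C)=C)C[C@]1(CC=C(C)C)C(=O)C(C(=O)c2ccccc2)C(O)=C(CC=C(C)C)C1=O | intermediate (leads only to the off-route diastereomer 9)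
8 | target, bicyclo[3.3.1]nonane-trione (enol form) | CC(C)=CC[C@H]1C[C@@]2(CC=C(C)C)C(=O)/C(=C(/O)c3ccccc3)C(=O)[C@](CC=C(C)C)(C2=O)C1(C)C | target
9 | diastereomer of 8 (C1 and C5 inverted relative to C7) | CC(C)=CC[C@H]1C[C@]2(CC=C(C)C)C(=O)/C(=C(/O)c3ccccc3)C(=O)[C@@](CC=C(C)C)(C2=O)C1(C)C | intermediate (off-route diastereomer from 7, removed by HPLC and discarded)

**Totals**
Total steps: 4. Longest linear sequence: 3 (1 → 3 → 6 → 8; equivalently 4 → 5 → 6 → 8).

**Three steps most likely to fail**
1. **Step 4 (chemoselective cyclization).** The risks are enol O-cyclization or reaction at the prenyl alkenes, and a modest yield after separation from 9.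
   - Fallback: change the mechanism to Co-catalysed metal-hydride hydrogen-atom transfer with radical-polar crossover, using Co(salen), PhSiH3 and an N-fluoropyridinium oxidant. This reacts preferentially at the 1,1-disubstituted alkene to give the tertiary C8 cation equivalent, which the C1 enol then traps.
2. **Step 3 (hindered dearomative alkylation, about 1:1 dr).** The β-branched primary iodide is a poor electrophile toward a fully substituted enolate carbon, and O-alkylation competes.
3. **Step 1 (statistical diprenylation, about 30%).**
   - Fallback: a regiocontrolled route through the tri-MOM-protected benzophenone. Use directed ortho-lithiation, then Cu-catalysed prenylation at each of the two ring positions, then MOM removal.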